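Ring B is read as the dehydrogenated form of a 4‑alkyl‑2‑methoxycyclohexane‑1,3‑dione. Its contiguous C2'–OH, C3'–OMe and C4'–OH beside the chain‑bearing C1', together with the unsubstituted C5'–C6' edge, map onto a substituted malonate and 1‑methoxybut‑3‑en‑2‑one. In one operation a conjugate addition makes C1'–C6' and a Claisen condensation makes C2'–C3', closing the six‑membered ring with every oxygen already in its final position. The precursor is a dimethyl malonate carrying the complete chain with ring A, its ketone masked as a dioxolane. Methyl esters are chosen because the ester left on the quaternary ring carbon must later be removed without harming the ketal.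

Key step: step 7

Remark: the target is achiral. The 1,3‑diones 13, 14 and 15 are drawn as diketones, though they should exist largely as enols; their stereocentres are racemic and vanish on aromatisation.

Step 1
Reactants: 1 5-(4-methoxyphenyl)pentanoic acid
Product: 3 N-methoxy-5-(4-methoxyphenyl)-N-methylpentanamide, via acyl imidazolide 2 (not isolated)
Conditions: CDI (1.1 equiv), CH2Cl2, rt; then MeNHOMe·HCl (1.2 equiv), rt
Reagents that add atoms: N,O-dimethylhydroxylamine hydrochloride, CNOC.Cl; 1,1'-carbonyldiimidazole, O=C(n1ccnc1)n1ccnc1 (imidazole unit in intermediate 2 only)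
Why: Acyl‑imidazole activation followed by acyl substitution by the hydroxylamine (Weinreb amide formation) is reliable for an unhindered aliphatic acid, and nothing else in 1 reacts with CDI.

Step 2
Reactants: 3 N-methoxy-5-(4-methoxyphenyl)-N-methylpentanamide; 4 vinylmagnesium bromide
Product: 5 7-(4-methoxyphenyl)hept-1-en-3-one
Conditions: CH2=CHMgBr (1.3 equiv), THF, −10 to 0 °C; inverse quench into cold 1 M HCl; used promptly
Reagents that add atoms: vinylmagnesium bromide (4), C=C[Mg]Br
Why: Weinreb ketone synthesis, in which the chelated tetrahedral adduct persists until the quench so that the Grignard reagent adds only once, and the acidic inverse quench keeps the released hydroxylamine protonated so that it cannot add to the new vinyl ketone.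

Step 3
Reactants: 5 7-(4-methoxyphenyl)hept-1-en-3-one; 6 dimethyl malonate
Product: 7 dimethyl 2-[7-(4-methoxyphenyl)-3-oxoheptyl]malonate
Conditions: 6 (3 equiv), NaOMe (0.1 equiv), MeOH, 0 °C to rt; AcOH quench
Reagents that add atoms: none
Why: Base‑catalysed Michael addition of the malonate carbanion to the unhindered vinyl ketone, where excess malonate suppresses double addition and the catalytic amount of methoxide at low temperature avoids the Claisen ring closure that this unprotected keto malonate would undergo with stoichiometric base.

Step 4
Reactants: 7 dimethyl 2-[7-(4-methoxyphenyl)-3-oxoheptyl]malonate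
Product: 8 dimethyl 2-{2-[2-(4-(4-methoxyphenyl)butyl)-1,3-dioxolan-2-yl]ethyl}malonate
Conditions: Me3SiOCH2CH2OSiMe3 (1.5 equiv), Me3SiOTf (0.05 equiv), CH2Cl2, −78 to −20 °C; pyridine quench
Reagents that add atoms: 1,2-bis(trimethylsilyloxy)ethane, C[Si](C)(C)OCCO[Si](C)(C)C
Why: Ketalisation with the bis‑silyl ether of ethylene glycol under Me3SiOTf catalysis (Noyori ketalisation) is driven by formation of hexamethyldisiloxane, forms no water and runs cold, so the malonate esters are not transesterified and the anisole ring is untouched.

Step 5
Reactants: 9 methoxyacetyl chloride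
Product: 10 N,2-dimethoxy-N-methylacetamide
Conditions: MeNHOMe·HCl (1.05 equiv), Et3N (2.2 equiv), CH2Cl2, 0 °C to rt; Et2O, filtration, distillation
Reagents that add atoms: N,O-dimethylhydroxylamine hydrochloride, CNOC.Cl
Why: Acylation of the hydroxylamine by the acid chloride (Weinreb amide formation) is fast and clean, and the non‑aqueous work‑up avoids loss of the small water‑soluble amide.

Step 6
Reactants: 10 N,2-dimethoxy-N-methylacetamide; 4 vinylmagnesium bromide
Product: 11 1-methoxybut-3-en-2-one
Conditions: CH2=CHMgBr (1.15 equiv), THF, −20 to 0 °C; inverse quench into cold 2 M HCl/Et2O; BHT (trace); kept cold as a concentrated ethereal solution and used at once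
Reagents that add atoms: vinylmagnesium bromide (4), C=C[Mg]Br
Why: Weinreb ketone synthesis as in step 2, where the chelated adduct prevents over‑addition, the acidic inverse quench prevents aza‑Michael addition of the released hydroxylamine, and cold handling with a radical inhibitor limits polymerisation of the volatile enone.

Step 7
Reactants: 8 dimethyl 2-{2-[2-(4-(4-methoxyphenyl)butyl)-1,3-dioxolan-2-yl]ethyl}malonate; 11 1-methoxybut-3-en-2-one
Product: 13 methyl 3-methoxy-1-{2-[2-(4-(4-methoxyphenyl)butyl)-1,3-dioxolan-2-yl]ethyl}-2,4-dioxocyclohexane-1-carboxylate (racemic; enolised at C3), via Michael adduct 12 (not isolated)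
Conditions: NaOMe (0.2 equiv), MeOH, 0 °C, slow addition of 11 (1.3 equiv); then NaOMe (1.5 equiv), 65 °C; 1 M HCl to pH 4 at 0 °C
Reagents that add atoms: none
Why: Methoxide deprotonates the substituted malonate 8, whose carbanion adds 1,4 to the unsubstituted vinyl terminus of 11 to give 12 (bond C1'–C6'); proton exchange in methanol then provides the ketone enolate on the methoxy‑bearing carbon, which attacks one of the two equivalent ester carbonyls and expels methoxide (bond C2'–C3'). The closest known reaction type is the Michael–Claisen (dimedone‑type) synthesis of cyclohexane‑1,3‑diones from malonates and enones. Ring B closes in the 6‑exo‑trig mode, through a six‑membered transition state with the ester C=O outside the ring. The only stereocentre formed, the quaternary C1', arises racemic under no control and needs none, because decarboxylation and aromatisation erase it, while C3' is enolised. Regioselectivity of the closure is secured by ring size, since the alternative enolate at C5' could only form a four‑membered ring, and chemoselectivity by the dioxolane, which removes the chain ketone as a competing enolate donor and acceptor. Final deprotonation of 13 at C3', between the two ketones, pulls the reversible steps forward and shields the non‑enolisable keto ester at C1' from retro‑Claisen attack by methoxide.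

Step 8
Reactants: 13 methyl 3-methoxy-1-{2-[2-(4-(4-methoxyphenyl)butyl)-1,3-dioxolan-2-yl]ethyl}-2,4-dioxocyclohexane-1-carboxylate
Product: 15 2-methoxy-4-{2-[2-(4-(4-methoxyphenyl)butyl)-1,3-dioxolan-2-yl]ethyl}cyclohexane-1,3-dione (racemic; largely enolic), via keto acid 14 (not isolated)
Conditions: 2 M NaOH, MeOH/H2O, 65 °C; 1 M HCl to pH 4 at 0 °C, EtOAc extraction; then toluene, 80 °C
Reagents that add atoms: none
Why: Ester saponification followed by thermal decarboxylation of the β‑keto acid is the classical end of the dimedone sequence; in the alkaline stage the dione is present as its enolate, which protects the ring from retro‑Claisen opening, and the brief cold acidification and anhydrous warming should leave the dioxolane intact.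

Step 9
Reactants: 15 2-methoxy-4-{2-[2-(4-(4-methoxyphenyl)butyl)-1,3-dioxolan-2-yl]ethyl}cyclohexane-1,3-dione
Product: 17 1-(2,4-dihydroxy-3-methoxyphenyl)-7-(4-methoxyphenyl)heptan-3-one (target), via ketal resorcinol 16 (not isolated)
Conditions: 10% Pd/C, diglyme, 160 °C, N2 stream; cool, filter under N2; then 1 M HCl (aq), rt
Reagents that add atoms: water, O
Why: Heterogeneous palladium‑catalysed dehydrogenation of a cyclohexane‑1,3‑dione to a resorcinol is a known aromatisation‑driven reaction in which the nitrogen stream removes hydrogen and the dioxolane keeps the chain ketone away from the dione, and the following acid‑catalysed ketal hydrolysis in water (no alcohol present, so no mixed ketal with the ortho phenol) should release the ketone.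

Compound list
1 | 5-(4-methoxyphenyl)pentanoic acid | COc1ccc(CCCCC(=O)O)cc1 | starting material
2 | 1-[5-(4-methoxyphenyl)pentanoyl]-1H-imidazole | COc1ccc(CCCCC(=O)n2ccnc2)cc1 | intermediate (not isolated)
3 | N-methoxy-5-(4-methoxyphenyl)-N-methylpentanamide | COc1ccc(CCCCC(=O)N(C)OC)cc1 | intermediate
4 | vinylmagnesium bromide | C=C[Mg]Br | starting material
5 | 7-(4-methoxyphenyl)hept-1-en-3-one | COc1ccc(CCCCC(=O)C=C)cc1 | intermediate
6 | dimethyl malonate | COC(=O)CC(=O)OC | starting material
7 | dimethyl 2-[7-(4-methoxyphenyl)-3-oxoheptyl]malonate | COC(=O)C(CCC(=O)CCCCc1ccc(OC)cc1)C(=O)OC | intermediate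
8 | dimethyl 2-{2-[2-(4-(4-methoxyphenyl)butyl)-1,3-dioxolan-2-yl]ethyl}malonate | COC(=O)C(CCC1(CCCCc2ccc(OC)cc2)OCCO1)C(=O)OC | intermediate (key-step precursor)
9 | methoxyacetyl chloride | COCC(=O)Cl | starting material
10 | N,2-dimethoxy-N-methylacetamide | COCC(=O)N(C)OC | intermediate
11 | 1-methoxybut-3-en-2-one | COCC(=O)C=C | intermediate (key-step precursor)
12 | dimethyl 2-(4-methoxy-3-oxobutyl)-2-{2-[2-(4-(4-methoxyphenyl)butyl)-1,3-dioxolan-2-yl]ethyl}malonate | COC(=O)C(CCC1(CCCCc2ccc(OC)cc2)OCCO1)(CCC(=O)COC)C(=O)OC | intermediate (not isolated)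
13 | methyl 3-methoxy-1-{2-[2-(4-(4-methoxyphenyl)butyl)-1,3-dioxolan-2-yl]ethyl}-2,4-dioxocyclohexane-1-carboxylate (racemic) | COC(=O)C1(CCC2(CCCCc3ccc(OC)cc3)OCCO2)CCC(=O)C(OC)C1=O | intermediate (key-step product)
14 | 3-methoxy-1-{2-[2-(4-(4-methoxyphenyl)butyl)-1,3-dioxolan-2-yl]ethyl}-2,4-dioxocyclohexane-1-carboxylic acid (racemic) | OC(=O)C1(CCC2(CCCCc3ccc(OC)cc3)OCCO2)CCC(=O)C(OC)C1=O | intermediate (not isolated)
15 | 2-methoxy-4-{2-[2-(4-(4-methoxyphenyl)butyl)-1,3-dioxolan-2-yl]ethyl}cyclohexane-1,3-dione (racemic) | COc1ccc(CCCCC2(CCC3CCC(=O)C(OC)C3=O)OCCO2)cc1 | intermediate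
16 | 2-methoxy-4-{2-[2-(4-(4-methoxyphenyl)butyl)-1,3-dioxolan-2-yl]ethyl}benzene-1,3-diol | COc1ccc(CCCCC2(CCc3ccc(O)c(OC)c3O)OCCO2)cc1 | intermediate (not isolated)
17 | 1-(2,4-dihydroxy-3-methoxyphenyl)-7-(4-methoxyphenyl)heptan-3-one | COc1ccc(CCCCC(=O)CCc2ccc(O)c(OC)c2O)cc1 | target

Total step count: 9. Longest linear sequence: 7 steps (steps 1, 2, 3, 4, 7, 8 and 9, from acid 1).

Steps most likely to fail

Step 7. Anionic polymerisation of the enone, or reversible addition of methoxide to it, may outrun attack by the hindered malonate anion, and the sequence may stall at the open‑chain adduct. The fallback feeds the acceptor from a latent form. It sets out from 11 as the crude ethereal solution of step 6: Me2NH (THF, 0 °C) should give the stable, distillable Mannich base 4-(dimethylamino)-1-methoxybutan-2-one F1. MeI in Et2O should then precipitate the quaternary salt 4-methoxy-N,N,N-trimethyl-3-oxobutan-1-aminium iodide F2. Added in portions to 8 and NaOMe (2.5 equiv) in MeOH at 0 to 65 °C, F2 should release the enone by E1cB elimination only at a low stationary concentration, where the sodiomalonate traps it at once. Adduct 12 forms as before and closes to 13, where the route is rejoined.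

Step 9. Hydrogen liberated on the catalyst may be transferred back, leading to disproportionation or hydrogenolysis of ring oxygen, and the acidic dione may trigger thermal ketal exchange at 160 °C. The fallback replaces the thermal dehydrogenation by a cold quinone oxidation of a diene. It sets out from 15: Me3SiOTf (2.4 equiv) and Et3N in CH2Cl2 at 0 °C should give the bis‑silyl dienol ether 2-[4-(4-methoxyphenyl)butyl]-2-{2-[3-methoxy-2,4-bis(trimethylsilyloxy)cyclohexa-1,3-dien-1-yl]ethyl}-1,3-dioxolane F3 (a double‑bond isomer would serve equally). DDQ (1.1 equiv, CH2Cl2, 0 °C) should aromatise this cyclohexadiene to the aryl bis‑silyl ether 2-{2-[3-methoxy-2,4-bis(trimethylsilyloxy)phenyl]ethyl}-2-[4-(4-methoxyphenyl)butyl]-1,3-dioxolane F4. 1 M HCl in THF at rt should then cleave both silyl ethers and the dioxolane, coming back to the route at the target 17.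

Step 6. The small, volatile, water‑soluble enone may be lost on isolation or polymerise, and the hydroxylamine released at the quench may add to it. The fallback avoids both amine and aqueous work‑up. It sets out from acid chloride 9: Stille acylation with tributyl(vinyl)stannane and Pd(PPh3)4 (zerovalent palladium, 2 mol %) in THF at 60 °C with a trace of BHT should give the enone directly, to be distilled away from the involatile tin residue. It comes back to the route at 11; new compounds on its way: none F0.

Further compounds
F1 | step 7 | 4-(dimethylamino)-1-methoxybutan-2-one | COCC(=O)CCN(C)C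
F2 | step 7 | 4-methoxy-N,N,N-trimethyl-3-oxobutan-1-aminium iodide | COCC(=O)CC[N+](C)(C)C.[I-]
F3 | step 9 | 2-[4-(4-methoxyphenyl)butyl]-2-{2-[3-methoxy-2,4-bis(trimethylsilyloxy)cyclohexa-1,3-dien-1-yl]ethyl}-1,3-dioxolane | COc1ccc(CCCCC2(CCC3=C(O[Si](C)(C)C)C(OC)=C(O[Si](C)(C)C)CC3)OCCO2)cc1
F4 | step 9 | 2-{2-[3-methoxy-2,4-bis(trimethylsilyloxy)phenyl]ethyl}-2-[4-(4-methoxyphenyl)butyl]-1,3-dioxolane | COc1ccc(CCCCC2(CCc3ccc(O[Si](C)(C)C)c(OC)c3O[Si](C)(C)C)OCCO2)cc1
F0 | step 6 | none | none
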